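**Strategy.** The target is a 6,12-seco-eudesmanolide whose ring-fusion bond C5–C10, shared by rings A and B, sits between C1 (β-hydroxyl) and C4 (exocyclic C4=C15). This pattern is read as a C1–C10 epoxide that has been attacked across a ten-membered ring by a C4=C5 alkene. The route therefore disconnects C5–C10: titanium(III) opens costunolide 1β,10α-epoxide, a crown-shaped epoxy-germacranolide one step from commercial costunolide, and in one operation forms that bond, both six-membered rings, the C5 and C10 stereocentres and the C4=C15 alkene, giving reynosin. C3 oxygenation, lactone opening to the methyl ester, O6 acylation and desilylation complete the synthesis.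

Key step: step 2

Assumption: eudesmane/germacrane numbering is used; the SMILES of the target, the epoxygermacranolide and the cyclised lactone were re-derived atom by atom and agree with one another (1β-O, 5α-H, 6α-O, 7α-H, 10β-CH3, plus 3β-OH in the target), so no structure needed correction, and commercial (+)-costunolide is taken as the natural enantiomer.

**Step 1**
Reactants: 1 (+)-costunolide (germacra-1(10)E,4E,11(13)-trien-6α,12-olide; H6β, H7α)
Product: 2 costunolide 1β,10α-epoxide (trans epoxide, C1–O β, C10–O α; 4E alkene and methylene lactone unchanged)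
Conditions: mCPBA (1.05 equiv), NaHCO3, CH2Cl2, 0 °C
Reagents that add atoms: mCPBA, OOC(=O)c1cccc(Cl)c1
Why: Prilezhaev epoxidation picks the most electron-rich alkene, the trisubstituted C1=C10 (C4=C5 is deactivated by the allylic lactone oxygen on C6, C11=C13 by conjugation), and delivers oxygen syn from the exposed outer face of the crown conformer, so the E-alkene becomes the trans 1β,10α-epoxide.

**Step 2**
Reactants: 2 costunolide 1β,10α-epoxide
Product: 3 reynosin (1β-hydroxyeudesma-4(15),11(13)-dien-6α,12-olide; 5α-H, 10β-CH3, trans-decalin)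
Conditions: Cp2TiCl2 (2.5 equiv), Mn dust, degassed THF, rt (gives Cp2TiCl); then 2, rt; 1 M HCl work-up
Reagents that add atoms: none
Why: Nugent–RajanBabu-type single-electron transfer from Cp2TiCl cleaves C10–O to the tertiary C10 radical while C1 keeps its β-oxygen as a titanium(IV) alkoxide; the radical adds across the ring to C5, and the tertiary C4 radical is intercepted by a second Cp2TiCl that removes a C15 hydrogen (mixed disproportionation/β-hydride loss) to leave C4=C15. The closest known reaction type is the titanocene(III)-mediated radical cyclisation of epoxypolyenes and of 1(10)-epoxygermacrolides to eudesmanolides. Ring A (C10–C1–C2–C3–C4–C5) closes 6-endo-trig and ring B (C10–C9–C8–C7–C6–C5) closes 6-exo-trig in the same bond-forming event. C10 (methyl β) and C5 (H α) are set by the chair–chair transition state of the crown conformer, with C14 and C15 on the β face and the trans-lactone at C6/C7 locking the fold, which gives the trans-decalin; C1 is inherited from the epoxide. The step needs opening at C10 rather than C1 (tertiary versus secondary radical), cyclisation faster than deoxygenation or reduction (C10 and C5 are held within bonding distance and dry aprotic THF offers no hydrogen donor) and exocyclic rather than endocyclic alkene formation (the bulky titanium at C4 reaches the unhindered methyl hydrogens), while the electron-poor C11=C13 lies far from both radical centres.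

**Step 3**
Reactants: 3 reynosin
Product: 4 3α-hydroxyreynosin (1β,3α-dihydroxyeudesma-4(15),11(13)-dien-6α,12-olide; axial 3-OH)
Conditions: SeO2 (0.5 equiv), t-BuOOH (2.5 equiv), CH2Cl2, rt
Reagents that add atoms: selenium dioxide, O=[Se]=O (transfers the oxygen); tert-butyl hydroperoxide, CC(C)(C)OO (re-oxidises selenium, ultimate oxygen source)
Why: Sharpless SeO2/t-BuOOH allylic hydroxylation: an ene reaction at C15 followed by a [2,3]-sigmatropic shift returns the alkene to C4=C15 and delivers oxygen to the C3 methylene (preferred over the tertiary C5–H) along the axial α trajectory, while the electron-poor C11=C13 does not react.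

**Step 4**
Reactants: 4 3α-hydroxyreynosin
Product: 5 3-oxoreynosin (1β-hydroxy-3-oxoeudesma-4(15),11(13)-dien-6α,12-olide), used crude
Conditions: activated MnO2 (20 equiv), CH2Cl2, rt; filter through Celite
Reagents that add atoms: none
Why: Chemoselective MnO2 oxidation of an allylic alcohol: only the C3 carbinol reacts (more slowly than usual because its C–H is equatorial, hence the large excess), the saturated C1 alcohol is left alone, and the neutral heterogeneous medium spares the β-hydroxy ketone from elimination and the exocyclic enone from migration into the ring.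

**Step 5**
Reactants: 5 3-oxoreynosin
Product: 6 3β-hydroxyreynosin (1β,3β-dihydroxyeudesma-4(15),11(13)-dien-6α,12-olide; equatorial 3-OH)
Conditions: NaBH4 (1.1 equiv), CeCl3·7H2O (1.2 equiv), MeOH, −78 °C
Reagents that add atoms: none
Why: Luche reduction: the cerium-activated carbonyl takes hydride 1,2 along the unhindered axial α trajectory, so the new C3 hydroxyl is equatorial and β, and Ce(III) at low temperature suppresses conjugate reduction of C4=C15 and C11=C13.

**Step 6**
Reactants: 6 3β-hydroxyreynosin
Product: 7 1β,3β-bis(triethylsilyloxy)eudesma-4(15),11(13)-dien-6α,12-olide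
Conditions: TESOTf (2.5 equiv), 2,6-lutidine (4 equiv), CH2Cl2, −78 → 0 °C
Reagents that add atoms: triethylsilyl triflate, CC[Si](CC)(CC)OS(=O)(=O)C(F)(F)F
Why: Silyl triflate silylation with a hindered pyridine base covers the allylic C3 and the neopentyl C1 hydroxyl under non-nucleophilic conditions that leave the methylene lactone untouched; TES is chosen so that the final deprotection can be mild.

**Step 7**
Reactants: 7 1β,3β-bis(triethylsilyloxy)eudesma-4(15),11(13)-dien-6α,12-olide
Product: 9 methyl 6α-hydroxy-1β,3β-bis(triethylsilyloxy)eudesma-4(15),11(13)-dien-12-oate, via potassium hydroxy-carboxylate 8 (not isolated)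
Conditions: KOH (1.2 equiv), THF–H2O, 0 °C → rt; evaporate, toluene azeotrope; MeI (5 equiv), KHCO3, DMF, 0 °C → rt
Reagents that add atoms: potassium hydroxide, [K+].[OH-]; iodomethane, CI
Why: Saponification by acyl–oxygen cleavage (C6 keeps its configuration) opens the trans-fused lactone irreversibly to the carboxylate, and SN2 O-methylation of that salt under near-neutral conditions gives the γ-hydroxy ester without the acid or strong base that would catalyse relactonisation or addition to C13.

**Step 8**
Reactants: 10 methyl 2-(hydroxymethyl)acrylate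
Product: 11 methyl 2-[(tert-butyldimethylsilyloxy)methyl]acrylate
Conditions: TBSCl, imidazole, CH2Cl2, 0 °C → rt
Reagents that add atoms: tert-butyldimethylsilyl chloride, CC(C)(C)[Si](C)(C)Cl
Why: Standard imidazole-promoted silylation (Corey conditions) of a primary allylic alcohol.

**Step 9**
Reactants: 11 methyl 2-[(tert-butyldimethylsilyloxy)methyl]acrylate
Product: 12 2-[(tert-butyldimethylsilyloxy)methyl]acrylic acid
Conditions: LiOH·H2O, THF–H2O, 0 °C → rt; 1 M HCl to pH 4 at 0 °C
Reagents that add atoms: lithium hydroxide, [Li+].[OH-]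
Why: Ester saponification of an unhindered methyl ester; the primary TBS ether tolerates aqueous hydroxide and brief acidification to pH 4 in the cold.

**Step 10**
Reactants: 9 methyl 6α-hydroxy-1β,3β-bis(triethylsilyloxy)eudesma-4(15),11(13)-dien-12-oate; 12 2-[(tert-butyldimethylsilyloxy)methyl]acrylic acid
Product: 14 methyl 6α-{2-[(tert-butyldimethylsilyloxy)methyl]acryloyloxy}-1β,3β-bis(triethylsilyloxy)eudesma-4(15),11(13)-dien-12-oate, via Yamaguchi mixed anhydride 13 (not isolated)
Conditions: 12 (2 equiv), 2,4,6-Cl3C6H2COCl, Et3N, toluene, rt; then 9, DMAP, rt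
Reagents that add atoms: none
Why: Yamaguchi esterification: the mixed anhydride and DMAP give an acylpyridinium reactive enough for the hindered equatorial C6 hydroxyl, in a medium too weakly basic for relactonisation, and the C6–O bond is not broken so its configuration stands.

**Step 11**
Reactants: 14 methyl 6α-{2-[(tert-butyldimethylsilyloxy)methyl]acryloyloxy}-1β,3β-bis(triethylsilyloxy)eudesma-4(15),11(13)-dien-12-oate
Product: 15 methyl 1β,3β-dihydroxy-6α-[2-(hydroxymethyl)acryloyloxy]eudesma-4(15),11(13)-dien-12-oate (CNP0247525.1)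
Conditions: HF·pyridine, pyridine, THF, 0 °C → rt
Reagents that add atoms: none
Why: Fluoride-mediated desilylation with pyridine-buffered HF removes the two secondary TES ethers and the primary TBS ether without touching the two acrylate esters or the allylic alcohol.

**Compound list**
1 | (+)-costunolide | O=C1O[C@@H]2/C=C(\C)/CC/C=C(\C)/CC[C@H]2C1=C | starting material
2 | costunolide 1β,10α-epoxide | O=C1O[C@@H]2/C=C(\C)/CC[C@H]3O[C@]3(C)CC[C@H]2C1=C | intermediate
3 | reynosin | O=C1O[C@@H]2[C@H]3C(=C)CC[C@@H](O)[C@]3(C)CC[C@H]2C1=C | intermediate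
4 | 3α-hydroxyreynosin | O=C1O[C@@H]2[C@H]3C(=C)[C@H](O)C[C@@H](O)[C@]3(C)CC[C@H]2C1=C | intermediate
5 | 3-oxoreynosin | O=C1O[C@@H]2[C@H]3C(=C)C(=O)C[C@@H](O)[C@]3(C)CC[C@H]2C1=C | intermediate
6 | 3β-hydroxyreynosin | O=C1O[C@@H]2[C@H]3C(=C)[C@@H](O)C[C@@H](O)[C@]3(C)CC[C@H]2C1=C | intermediate
7 | 1β,3β-bis(triethylsilyloxy)eudesma-4(15),11(13)-dien-6α,12-olide | O=C1O[C@@H]2[C@H]3C(=C)[C@@H](O[Si](CC)(CC)CC)C[C@@H](O[Si](CC)(CC)CC)[C@]3(C)CC[C@H]2C1=C | intermediate
8 | potassium 6α-hydroxy-1β,3β-bis(triethylsilyloxy)eudesma-4(15),11(13)-dien-12-oate | O[C@@H]1[C@H]2C(=C)[C@@H](O[Si](CC)(CC)CC)C[C@@H](O[Si](CC)(CC)CC)[C@]2(C)CC[C@H]1C(=C)C(=O)[O-].[K+] | intermediate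
9 | methyl 6α-hydroxy-1β,3β-bis(triethylsilyloxy)eudesma-4(15),11(13)-dien-12-oate | O[C@@H]1[C@H]2C(=C)[C@@H](O[Si](CC)(CC)CC)C[C@@H](O[Si](CC)(CC)CC)[C@]2(C)CC[C@H]1C(=C)C(=O)OC | intermediate
10 | methyl 2-(hydroxymethyl)acrylate | C=C(CO)C(=O)OC | starting material
11 | methyl 2-[(tert-butyldimethylsilyloxy)methyl]acrylate | C=C(CO[Si](C)(C)C(C)(C)C)C(=O)OC | intermediate
12 | 2-[(tert-butyldimethylsilyloxy)methyl]acrylic acid | C=C(CO[Si](C)(C)C(C)(C)C)C(=O)O | intermediate
13 | 2-[(tert-butyldimethylsilyloxy)methyl]acrylic 2,4,6-trichlorobenzoic anhydride | C=C(CO[Si](C)(C)C(C)(C)C)C(=O)OC(=O)c1c(Cl)cc(Cl)cc1Cl | intermediate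
14 | methyl 6α-{2-[(tert-butyldimethylsilyloxy)methyl]acryloyloxy}-1β,3β-bis(triethylsilyloxy)eudesma-4(15),11(13)-dien-12-oate | C=C(CO[Si](C)(C)C(C)(C)C)C(=O)O[C@@H]1[C@H]2C(=C)[C@@H](O[Si](CC)(CC)CC)C[C@@H](O[Si](CC)(CC)CC)[C@]2(C)CC[C@H]1C(=C)C(=O)OC | intermediate
15 | methyl 1β,3β-dihydroxy-6α-[2-(hydroxymethyl)acryloyloxy]eudesma-4(15),11(13)-dien-12-oate | C=C(CO)C(=O)O[C@@H]1[C@H]2C(=C)[C@@H](O)C[C@@H](O)[C@]2(C)CC[C@H]1C(=C)C(=O)OC | target

**Count.** Total steps: 11. Longest linear sequence: 9 (steps 1–7, 10, 11 from costunolide); steps 8–9 make the side-chain acid.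

**Steps most likely to fail**

Step 2. The C10 radical may be captured by a second titanium(III) before it cyclises, which returns the alkene by deoxygenation, or the C4 radical may be reduced or lose a ring hydrogen instead of a C15 hydrogen. The fallback leaves the radical manifold for the cationic one and sets out from 2: BF3·OEt2 in CH2Cl2 at low temperature ionises the C10–O bond, the C4=C5 alkene captures the C10 cation through the same chair–chair fold with inversion at C10, and proton loss from the C4 cation should give 3 together with its Δ3 isomer santamarine F1, which is removed by chromatography (silver nitrate-doped silica if needed). The route is rejoined at 3.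

Step 7. Hydroxide may add to C13, or the γ-hydroxy ester may close back to the lactone with loss of methanol during methylation or isolation. The fallback masks the methylene first and sets out from 7: dimethylamine in THF adds to C13 (aza-Michael) to give the 13-dimethylamino-11βH-dihydro lactone F2; sodium methoxide in methanol, which can no longer add to C13, opens the lactone to the amino hydroxy methyl ester F3; iodomethane quaternises nitrogen to the trimethylammonium iodide F4, and aqueous NaHCO3 eliminates trimethylamine (E1cB) to restore C11=C13. The route is rejoined at 9. The C11 configuration of F2–F4 is assumed (thermodynamic protonation) and is erased in the elimination.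

Step 10. Acylation of the hindered C6 hydroxyl may be slow enough for relactonisation or for DMAP addition to the activated acrylate to compete. The fallback builds the acyl group on the substrate and sets out from 9: DCC-mediated acylation with diethylphosphonoacetic acid, which reacts through a small, highly electrophilic phosphonoketene, should give the 6-O-(diethoxyphosphorylacetyl) ester F5; aqueous formaldehyde and K2CO3 in THF (Villiéras hydroxymethylation followed by Horner–Wadsworth–Emmons olefination) convert the phosphonoacetate into the 2-(hydroxymethyl)acrylate, giving the bis-TES ether of the target F6; HF·pyridine then removes the two TES groups. The route is rejoined at 15.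

**Further compounds**
F1 | step 2 | santamarine (1β-hydroxyeudesma-3,11(13)-dien-6α,12-olide) | O=C1O[C@@H]2[C@H]3C(C)=CC[C@@H](O)[C@]3(C)CC[C@H]2C1=C
F2 | step 7 | 13-dimethylamino-1β,3β-bis(triethylsilyloxy)-11βH-eudesm-4(15)-en-6α,12-olide | O=C1O[C@@H]2[C@H]3C(=C)[C@@H](O[Si](CC)(CC)CC)C[C@@H](O[Si](CC)(CC)CC)[C@]3(C)CC[C@H]2[C@@H]1CN(C)C
F3 | step 7 | methyl 13-dimethylamino-6α-hydroxy-1β,3β-bis(triethylsilyloxy)-11βH-eudesm-4(15)-en-12-oate | O[C@@H]1[C@H]2C(=C)[C@@H](O[Si](CC)(CC)CC)C[C@@H](O[Si](CC)(CC)CC)[C@]2(C)CC[C@H]1[C@H](CN(C)C)C(=O)OC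
F4 | step 7 | N-methyl quaternary ammonium iodide of F3 | O[C@@H]1[C@H]2C(=C)[C@@H](O[Si](CC)(CC)CC)C[C@@H](O[Si](CC)(CC)CC)[C@]2(C)CC[C@H]1[C@H](C[N+](C)(C)C)C(=O)OC.[I-]
F5 | step 10 | methyl 6α-[(diethoxyphosphoryl)acetoxy]-1β,3β-bis(triethylsilyloxy)eudesma-4(15),11(13)-dien-12-oate | CCOP(=O)(OCC)CC(=O)O[C@@H]1[C@H]2C(=C)[C@@H](O[Si](CC)(CC)CC)C[C@@H](O[Si](CC)(CC)CC)[C@]2(C)CC[C@H]1C(=C)C(=O)OC
F6 | step 10 | methyl 6α-[2-(hydroxymethyl)acryloyloxy]-1β,3β-bis(triethylsilyloxy)eudesma-4(15),11(13)-dien-12-oate | C=C(CO)C(=O)O[C@@H]1[C@H]2C(=C)[C@@H](O[Si](CC)(CC)CC)C[C@@H](O[Si](CC)(CC)CC)[C@]2(C)CC[C@H]1C(=C)C(=O)OC
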